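(The readings stem from a simulated flask for an exercise, noise included.)

At early times starting material goes before target comes. In the red run, after 0.333 h, 46.6% of the charge has left, yet target reads 2.2%, so something stands between the two.

| flask | starting material | partner | second reagent | third reagent | temperature | remark | time |
|---|---|---|---|---|---|---|---|
| amber | 0.018 M | 0.030 M | 0.0171 M | 0.0216 M | 79 °C | run made earlier |  |
| red | 0.018 M | 0.048 M | 0.0171 M | 0.0216 M | 87 °C | run made earlier |  |
| green | 0.018 M | 0.0216 M | 0.0171 M | 0.043 M | 79 °C | run made earlier |  |
| winter | 0.018 M | 0.0216 M | 0.0171 M | 0.0216 M | 75 °C |  | 8.0 h |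
| noon | 0.018 M | 0.0216 M | 0.0171 M | 0.0216 M |  | at 75 °C until 4.0 h, from then on at 90 °C | 8.0 h |
| dawn | 0.018 M | 0.0216 M | 0.0171 M | 0.0216 M | 90 °C |  | 8.0 h |

- amber (time / h: target / %, starting material / %): 0.667: 1.3, 65.3; 1.33: 6.9, 46.1; 2.50: 21.3, 26.4; 4.00: 36.6, 13.5; 8.00: 58.0, 4.2
- red (time / h: target / %, starting material / %): 0.333: 2.2, 53.4; 1.00: 17.8, 18.7; 2.00: 41.0, 4.8; 3.00: 55.3, 1.5; 4.00: 63.3, 0.5
- green (time / h: target / %, starting material / %): 0.667: 0.9, 72.2; 2.00: 14.4, 43.5; 4.00: 33.1, 24.6; 6.00: 44.7, 15.8; 8.00: 53.2, 10.4

(readings scatter by 0.3 percentage points)

- what was read earlier has a scatter of 0.3 percentage points, one standard deviation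
- a reading or a percentage of target counts all its forms, free or not

- the flask that comes out highest in amount of target, in percent of the starting material charged, or "all alike" when all lie within 1.5 percentage points (winter / noon / dawn / all alike)
- target at the end, in percent of the starting material charged, winter
- target at the end, in percent of the starting material charged, noon
- target at the end, in percent of the starting material charged, dawn

The symmetric case gives the zero of the scale. If each reagent is spent one to one with starting material, which is an assumption here, the lowest reagent charge over the starting material charged bounds target. In winter, noon and dawn the second reagent has the lowest charge, so this ratio is 95.0%, the ceiling.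

The red run, with the same second reagent charge, gives the ladder of times. Its first rung is the loss of starting material, which falls by a factor e in about 0.793 h between its second and fourth readings. The gap is whatever of the charge is neither starting material nor target. It is the slower rung, read from the last two readings: it shrinks by a factor e in about 5.66 h, much longer than the first rung. So at 4.00 h the red run has starting material down to 0.5%, while target stands at 63.3%, which is 66.6% of the ceiling.

Dawn is hotter than the red run and runs twice as long, though with less partner. The reckoning here places dawn between 63.3% and the ceiling, as an estimate. Noon shares winter's first 4.0 h and then takes dawn's temperature, so the reckoning ranks dawn above noon and noon above winter.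

The forecast names dawn as highest, with winter 42% (38% to 46%), noon 66% (60% to 71%) and dawn 74% (66% to 80%), on the grounds that a slowly falling constant of its second step “hints at small losses, so I trim these slightly”.

Winter gives 41.3%, noon 61.3% and dawn 70.7%, so dawn is highest, at 74.4% of the ceiling.

    third reagent + intermediate B → target (k = 2.69 M⁻¹ min⁻¹, Ea = 60.0 kJ mol⁻¹)
    second reagent + intermediate A → intermediate B (k = 1.19 M⁻¹ min⁻¹, Ea = 85.0 kJ mol⁻¹)
    crystals ⇌ target, rate k3*(cs3 - [target]) while solid is left; crystals form when [target] > cs3 (solubility = 9.90 mM, k = 4.08 min⁻¹)
    starting material + second reagent → side product (k = 0.159 M⁻¹ min⁻¹, Ea = 73.0 kJ mol⁻¹)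
    starting material + partner → intermediate A (k = 0.859 M⁻¹ min⁻¹, Ea = 87.0 kJ mol⁻¹)
    (constants at 90 °C)

The neighbour is dawn with third reagent cut to 0.0086 M, which is 0.478 equiv to starting material. Third reagent now has the lowest charge, so the ceiling of this neighbour drops to 47.8%. The neighbour ends with 47.2% target, 98.7% of that ceiling. Third reagent, the limiting reagent of this flask, is down to 1.25% of its own charge, and intermediate B holds 24.8% of the starting material charged.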